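The ring is numbered so that C1 carries OAc, C2 and C3 carry the free hydroxyls, C4=C5 is the alkene, C5 holds the C7 benzoyloxymethyl group and C6 carries the ring benzoate. The route rests on cutting C5–C6. The C4=C5–C7 acrylate unit beside the C6 carbinol of the cyclohexene is a Morita–Baylis–Hillman pattern. One phosphine-catalysed cyclisation of an open-chain formyl enoate forms that bond, closes the six-membered ring and sets C6. C3, C2 and C1 come unchanged from C2, C3 and C4 of D-arabinose. In the precursor the trans C2/C3 diol is tied up as a butane-2,3-diacetal and C1–O alone carries a silyl group. The chain is therefore pre-folded, and the acetate later meets a single free hydroxyl.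

Key step: step 7

Remark (numbering): ring numbers are also used for open-chain compounds. C4 = sugar C1, C3 = sugar C2, C2 = sugar C3, C1 = sugar C4 and C6 = sugar C5; C5 and C7 come from the ylide.
Remark (configuration): C1–O and C2–O lie on one face (upper), and C3–O and C6–O lie on the other (lower). The target is (1S,2S,3R,6S) in this numbering.
Remark (stereocontrol): C5 and C2 both become ring atoms, so a 1,2-anti (Felkin–Anh type) addition at C6 would correspond to a cis C6/C1 diol. The required trans relationship is therefore drawn from a conformational lock, not from an open-chain model.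
Assumption: starting materials are numbered when their atoms reach the target (1, 6, 13, 16). Protecting-group reagents appear on the reagent lines only.

Step 1
Reactants: 1 D-arabinose
Product: 2 benzyl β-D-arabinopyranoside
Conditions: BnOH (solvent), HCl (gas, cat.), rt; crystallisation (Et2O)
Reagents that add atoms: benzyl alcohol, OCc1ccccc1
Why: Fischer glycosidation under equilibrating conditions should give the pyranoside with the anomeric benzyloxy group axial (β-D, cis to O2) because of the anomeric effect, this anomer crystallises, and the anomeric centre is removed again in step 4.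

Step 2
Reactants: 2 benzyl β-D-arabinopyranoside
Product: 3 benzyl 2,3-O-[(2S,3S)-2,3-dimethoxybutane-2,3-diyl]-β-D-arabinopyranoside
Conditions: butane-2,3-dione, HC(OMe)3, CSA (cat.), MeOH, reflux
Reagents that add atoms: butane-2,3-dione, CC(=O)C(C)=O; methanol, CO
Why: Reversible acid-catalysed 1,2-diacetal formation (butane diacetal protection) should settle on the trans-diequatorial O2/O3 pair as a trans-fused chair dioxane rather than on the cis O3/O4 pair, with the two new acetal centres set (S,S) by the double anomeric effect that places both methoxy groups axial, so sugar O4 (future C1–O) stays as the only free hydroxyl.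

Step 3
Reactants: 3 benzyl 2,3-O-diacetal arabinopyranoside
Product: 4 benzyl 4-O-(tert-butyldimethylsilyl)-2,3-O-[(2S,3S)-2,3-dimethoxybutane-2,3-diyl]-β-D-arabinopyranoside
Conditions: TBSOTf, 2,6-lutidine, CH2Cl2, 0 °C
Reagents that add atoms: tert-butyldimethylsilyl triflate, CC(C)(C)[Si](C)(C)OS(=O)(=O)C(F)(F)F
Why: Silyl ether formation with a silyl triflate and a non-nucleophilic base covers the single, axial and hindered hydroxyl and leaves the glycoside and the diacetal untouched.

Step 4
Reactants: 4 fully protected benzyl arabinopyranoside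
Product: 5 4-O-(tert-butyldimethylsilyl)-2,3-O-[(2S,3S)-2,3-dimethoxybutane-2,3-diyl]-D-arabinopyranose (lactol, anomeric mixture)
Conditions: H2 (1 atm), Pd/C, EtOAc, rt
Reagents that add atoms: none
Why: Catalytic hydrogenolysis cleaves only the benzylic C–O bond, ethyl acetate avoids the acid-induced loss of silyl or acetal groups met in alcohols, and the anomeric mixture does not matter because this carbon becomes sp2 in step 5.

Step 5
Reactants: 5 lactol; 6 ethyl (triphenylphosphoranylidene)acetate
Product: 7 ethyl (E)-6-O-(tert-butyldimethylsilyl)-2,3-dideoxy-4,5-O-[(2S,3S)-2,3-dimethoxybutane-2,3-diyl]-D-arabino-hept-2-enonate (free primary C6–OH in ring numbering)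
Conditions: 6, PhCO2H (cat.), toluene, 80 °C
Reagents that add atoms: ethyl (triphenylphosphoranylidene)acetate (6), CCOC(=O)C=P(c1ccccc1)(c1ccccc1)c1ccccc1
Why: Wittig olefination of the lactol with the stabilised ylide should give mainly the E enoate and frees sugar O5 as the primary alcohol, while the carboxylic acid co-catalyst speeds ring opening and keeps the medium non-basic so that neither oxa-Michael closure nor O-to-O silyl migration sets in.

Step 6
Reactants: 7 hydroxy enoate
Product: 8 formyl enoate (C6 aldehyde; E C4=C5–C7 ethyl ester; C1–OTBS; C2–O/C3–O in the diacetal; D-arabino configuration)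
Conditions: TEMPO (cat.), PhI(OAc)2, CH2Cl2, rt
Reagents that add atoms: none
Why: TEMPO-catalysed oxidation with PhI(OAc)2 as terminal oxidant stops at the aldehyde under base-free conditions, which protects C1 from epimerisation and the C2 oxygen from β-elimination.

Step 7
Reactants: 8 formyl enoate
Product: 11 cyclohexene C7 ethyl ester with free C6–OH (lower face; C1–OTBS upper face; C2–O upper and C3–O lower in the diacetal), via phosphonium enolate 9 (not isolated), via phosphonium aldolate 10 (not isolated)
Conditions: PMe3 (0.3 equiv), t-BuOH/THF, 0.02 M, argon, rt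
Reagents that add atoms: none
Why: PMe3 adds reversibly to C4 of 8 to give phosphonium ester enolate 9, whose α-carbon C5 attacks the C6 aldehyde to give aldolate 10; alcohol-relayed proton transfer from C5 to oxygen and E1cB loss of PMe3 then rebuild C4=C5 inside the new ring. The closest known reaction type is the intramolecular Morita–Baylis–Hillman cyclisation of ω-formyl α,β-unsaturated esters under trialkylphosphine catalysis. The cyclohexene closes in a 6-(enolexo)-exo-trig mode and ends up trans-fused to the chair dioxane, on which the C4 and C1 arms are vicinal, diequatorial and hence already gauche. C6 is controlled by this lock: C1–OTBS must sit axial, and because the aldol step is reversible while proton transfer and elimination limit turnover, the aldolate that goes on should be the one with the C6 oxygen axial on the opposite face, anti to the C1–O dipole and free of A1,3 strain with the exocyclic ester enolate (A1,2 strain with the ester in 11), which is the C6/C1 trans relationship of the target. The step needs chemoselectivity for conjugate addition over enolisation of the α-silyloxy aldehyde (C1 epimerisation, loss of the C2 oxygen), which a small, nucleophilic but weakly basic phosphine, the poor acetal leaving group at C2 and high dilution should secure. Enoate geometry is erased in 9, so any Z isomer converges, and the trans-diaxial C1–O/C6–O arrangement prevents silyl migration to the new alkoxide.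

Step 8
Reactants: 11 cyclohexene ester
Product: 12 C6,C7-diol (C5–CH2OH; other groups as in 11)
Conditions: i-Bu2AlH (4 equiv), CH2Cl2, −78 to −20 °C; aq. potassium sodium tartrate
Reagents that add atoms: none
Why: Excess i-Bu2AlH effects 1,2-reduction of the conjugated ester to the allylic alcohol at low temperature, where the silyl ether and the diacetal are inert and no stereocentre is touched.

Step 9
Reactants: 12 diol; 13 benzoyl chloride
Product: 14 C6,C7-dibenzoate (C1–OTBS; C2/C3 diacetal)
Conditions: 13 (3 equiv), pyridine, DMAP (cat.), CH2Cl2, 0 °C to rt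
Reagents that add atoms: benzoyl chloride (13), O=C(Cl)c1ccccc1
Why: DMAP-catalysed acylation esterifies the only two free hydroxyls (primary C7–OH and pseudoaxial allylic C6–OH) with retention at C6.

Step 10
Reactants: 14 dibenzoate
Product: 15 C1 alcohol (C6,C7-dibenzoate; C2/C3 diacetal)
Conditions: HF·pyridine, THF, 0 °C to rt
Reagents that add atoms: none
Why: Fluoride-driven cleavage of the Si–O bond under mildly acidic conditions frees C1–OH alone, and benzoate migration from C6–O is geometrically excluded because the diacetal lock holds the two oxygens trans-diaxial.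

Step 11
Reactants: 15 C1 alcohol; 16 acetic anhydride
Product: 17 C1 acetate (C6,C7-dibenzoate; C2/C3 diacetal)
Conditions: 16, pyridine, DMAP (cat.), CH2Cl2, rt
Reagents that add atoms: acetic anhydride (16), CC(=O)OC(C)=O
Why: DMAP-catalysed acetylation meets a single hydroxyl, so no regioselectivity is required.

Step 12
Reactants: 17 C1 acetate
Product: 18 target CNP0213675.1
Conditions: TFA/H2O (9:1), CH2Cl2, 0 °C; co-evaporation with toluene
Reagents that add atoms: none
Why: Acid hydrolysis of the diacetal breaks the C–O bonds on the butane side only, so the ring C–O bonds and their configuration are kept, and a short, cold exposure with non-basic work-up should leave the three esters in place.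

Compound list
1 | D-arabinose | O=C[C@@H](O)[C@H](O)[C@H](O)CO | starting material
2 | benzyl β-D-arabinopyranoside | c1ccccc1CO[C@H]1[C@@H](O)[C@H](O)[C@H](O)CO1 | intermediate
3 | benzyl 2,3-O-[(2S,3S)-2,3-dimethoxybutane-2,3-diyl]-β-D-arabinopyranoside | c1ccccc1CO[C@H]1[C@H]2O[C@](C)(OC)[C@@](C)(OC)O[C@@H]2[C@H](O)CO1 | intermediate
4 | benzyl 4-O-TBS-2,3-O-[(2S,3S)-2,3-dimethoxybutane-2,3-diyl]-β-D-arabinopyranoside | c1ccccc1CO[C@H]1[C@H]2O[C@](C)(OC)[C@@](C)(OC)O[C@@H]2[C@H](O[Si](C)(C)C(C)(C)C)CO1 | intermediate
5 | 4-O-TBS-2,3-O-diacetal-D-arabinopyranose (lactol, anomeric mixture) | OC1[C@H]2O[C@](C)(OC)[C@@](C)(OC)O[C@@H]2[C@H](O[Si](C)(C)C(C)(C)C)CO1 | intermediate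
6 | ethyl (triphenylphosphoranylidene)acetate | CCOC(=O)C=P(c1ccccc1)(c1ccccc1)c1ccccc1 | starting material
7 | hydroxy enoate (E; C1–OTBS; C2/C3 diacetal; C6 CH2OH) | CCOC(=O)/C=C/[C@H]1O[C@](C)(OC)[C@@](C)(OC)O[C@@H]1[C@H](O[Si](C)(C)C(C)(C)C)CO | intermediate
8 | formyl enoate (key-step precursor) | CCOC(=O)/C=C/[C@H]1O[C@](C)(OC)[C@@](C)(OC)O[C@@H]1[C@H](O[Si](C)(C)C(C)(C)C)C=O | intermediate
9 | phosphonium enolate (PMe3 on C4; C4 unassigned) | CCOC([O-])=CC([P+](C)(C)C)[C@H]1O[C@](C)(OC)[C@@](C)(OC)O[C@@H]1[C@H](O[Si](C)(C)C(C)(C)C)C=O | intermediate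
10 | phosphonium aldolate (C4 and C5 unassigned) | CCOC(=O)C1C([P+](C)(C)C)[C@H]2O[C@](C)(OC)[C@@](C)(OC)O[C@@H]2[C@H](O[Si](C)(C)C(C)(C)C)[C@H]1[O-] | intermediate
11 | cyclohexene C7 ethyl ester with free C6–OH (key-step product) | CCOC(=O)C1=C[C@H]2O[C@](C)(OC)[C@@](C)(OC)O[C@@H]2[C@H](O[Si](C)(C)C(C)(C)C)[C@H]1O | intermediate
12 | C6,C7-diol | OCC1=C[C@H]2O[C@](C)(OC)[C@@](C)(OC)O[C@@H]2[C@H](O[Si](C)(C)C(C)(C)C)[C@H]1O | intermediate
13 | benzoyl chloride | O=C(Cl)c1ccccc1 | starting material
14 | C6,C7-dibenzoate, C1–OTBS | O=C(c1ccccc1)OCC1=C[C@H]2O[C@](C)(OC)[C@@](C)(OC)O[C@@H]2[C@H](O[Si](C)(C)C(C)(C)C)[C@H]1OC(=O)c1ccccc1 | intermediate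
15 | C6,C7-dibenzoate, C1–OH | O=C(c1ccccc1)OCC1=C[C@H]2O[C@](C)(OC)[C@@](C)(OC)O[C@@H]2[C@H](O)[C@H]1OC(=O)c1ccccc1 | intermediate
16 | acetic anhydride | CC(=O)OC(C)=O | starting material
17 | C1 acetate, C6,C7-dibenzoate, C2/C3 diacetal | O=C(c1ccccc1)OCC1=C[C@H]2O[C@](C)(OC)[C@@](C)(OC)O[C@@H]2[C@H](OC(C)=O)[C@H]1OC(=O)c1ccccc1 | intermediate
18 | CNP0213675.1, (1S,2S,3R,6S) in ring numbering | CC(=O)O[C@H]1[C@@H](O)[C@H](O)C=C(COC(=O)c2ccccc2)[C@@H]1OC(=O)c1ccccc1 | target

Total step count: 12. Longest linear sequence: 12 steps, from D-arabinose.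

Steps most likely to fail

Step 7. Phosphine addition to the β,γ-substituted enoate may be slower than enolisation of the α-silyloxy aldehyde. In that case epimerisation at C1, elimination of the C2 oxygen or oligomerisation would take over. Incomplete facial control at C6 would have to be removed by chromatography at 11. The fallback replaces catalysis by a stoichiometric sulfur-triggered Michael–aldol cyclisation followed by base-induced elimination.
- It sets out from 8. PhSLi (PhSH, n-BuLi, THF, −78 °C) adds to C4, and the lithium enolate closes onto C6 to give the 4-phenylthio aldol F1. The C6 oxygen is again expected anti to the axial C1–O dipole.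
- mCPBA (2.2 equiv, CH2Cl2, 0 °C) gives the sulfone F2.
- DBU (CH2Cl2, 0 °C) removes the acidic C5–H and triggers E1cB elimination, which needs no syn alignment. The sequence comes back to the route at 11.

Step 12. Once the diacetal lock is gone, acid may promote acetyl migration from C1–O to the cis C2–OH, or partial ester hydrolysis. The fallback installs the acetate last, by regioselective opening of a cyclic orthoester.
- It sets out from 15. TFA/H2O (9:1, 0 °C) removes the diacetal while no acetate is present and gives the triol F3.
- MeC(OMe)3 and CSA (cat.) in CH2Cl2 form the C1/C2 orthoacetate F4, since only the cis pair can carry the five-membered ring.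
- 80% aqueous AcOH at rt opens it to the axial ester and the equatorial alcohol. A1,2 strain with the C5 substituent keeps C6–OBz pseudoaxial and hence C1–O axial, so the acetate should end on C1. The sequence comes back at 18.

Step 2. In hot acidic methanol the diacetal may partly bridge the cis O3/O4 pair, and the benzyl glycoside may exchange with the solvent. The fallback blocks sugar O4 first.
- It sets out from 2. PhC(OMe)3 and CSA (cat.) in MeCN at rt form the 3,4-orthobenzoate F5 on the cis pair.
- Aqueous AcOH opens it to the axial ester, benzyl 4-O-benzoyl-β-D-arabinopyranoside F6.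
- Diacetal formation at rt (butane-2,3-dione, HC(OMe)3, BF3·OEt2 cat., MeOH) then finds only the O2/O3 diol and gives the 2,3-diacetal 4-benzoate F7.
- Zemplén deacylation (NaOMe cat., MeOH) comes back to the route at 3.

Further compounds
F1 | step 7 | 4-phenylthio aldol (ethyl 4-phenylthio-6-hydroxycyclohexanecarboxylate, C1–OTBS, C2/C3 diacetal, C4 and C5 unassigned) | CCOC(=O)C1C(Sc3ccccc3)[C@H]2O[C@](C)(OC)[C@@](C)(OC)O[C@@H]2[C@H](O[Si](C)(C)C(C)(C)C)[C@H]1O
F2 | step 7 | sulfone (4-phenylsulfonyl analogue of F1) | CCOC(=O)C1C(S(=O)(=O)c3ccccc3)[C@H]2O[C@](C)(OC)[C@@](C)(OC)O[C@@H]2[C@H](O[Si](C)(C)C(C)(C)C)[C@H]1O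
F3 | step 12 | triol (C1,C2,C3-triol, C6,C7-dibenzoate) | O=C(c1ccccc1)OCC1=C[C@@H](O)[C@H](O)[C@H](O)[C@H]1OC(=O)c1ccccc1
F4 | step 12 | C1/C2 orthoacetate (orthoester carbon unassigned) | O=C(c1ccccc1)OCC1=C[C@@H](O)[C@@H]2OC(C)(OC)O[C@@H]2[C@H]1OC(=O)c1ccccc1
F5 | step 2 | 3,4-orthobenzoate (benzyl 3,4-O-(α-methoxybenzylidene)-β-D-arabinopyranoside, orthoester carbon unassigned) | c1ccccc1CO[C@H]1[C@@H](O)[C@@H]2OC(OC)(c3ccccc3)O[C@@H]2CO1
F6 | step 2 | benzyl 4-O-benzoyl-β-D-arabinopyranoside | c1ccccc1CO[C@H]1[C@@H](O)[C@H](O)[C@H](OC(=O)c2ccccc2)CO1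
F7 | step 2 | 2,3-diacetal 4-benzoate (benzyl 4-O-benzoyl-2,3-O-[(2S,3S)-2,3-dimethoxybutane-2,3-diyl]-β-D-arabinopyranoside) | c1ccccc1CO[C@H]1[C@H]2O[C@](C)(OC)[C@@](C)(OC)O[C@@H]2[C@H](OC(=O)c2ccccc2)CO1
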